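At early times the runs already show a pattern: at equal equivalents, gamma at 6.00 min reads 9.9% free electrophile and alpha at 4.00 min reads 8.4%, which agree within the scatter. Both have the same product of charged c(electrophile) and time, 3.60 M·s. I call this product the exposure; for this flask it is 14.4 M·s.

| flask | electrophile | nucleophile | buffer base | buffer acid | remark | time |
|---|---|---|---|---|---|---|
| gamma | 0.010 M | 0.90 equiv | 3 equiv | 0.10 equiv | run made earlier |  |
| alpha | 0.015 M | 0.90 equiv | 3 equiv | 0.10 equiv | run made earlier |  |
| beta | 0.020 M | 0.45 equiv | 3 equiv | 0.10 equiv | run made earlier |  |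
| flask | 0.020 M | 0.900 equiv | 3.00 equiv | 0.100 equiv |  | 12 min |

- gamma (time / min: electrophile / %, product / %): 2.00: 21.8, 42.0; 4.00: 15.1, 52.0; 6.00: 9.9, 57.2; 8.00: 6.3, 59.9; 10.0: 5.2, 64.4
- alpha (time / min: electrophile / %, product / %): 2.00: 16.1, 46.1; 4.00: 8.4, 55.5; 6.00: 8.0, 58.8; 8.00: 5.7, 63.3; 10.0: 3.5, 61.9
- beta (time / min: electrophile / %, product / %): 2.00: 34.9, 34.2; 4.00: 24.6, 39.9; 6.00: 20.0, 41.9; 8.00: 17.4, 44.4; 10.0: 19.0, 43.2

(scatter of a reading: 1 percentage point)

- a reading or a percentage of product counts all its forms, free or not
- what has gone from electrophile into another species counts as reacted, even if it can come back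
- the earlier runs do not show the pH; that part of a forecast is a guess
- a reading of electrophile is of its free form alone

1. part of the electrophile that has reacted at 12 min
2. pH of the solution at 12 min

Alpha ends at exposure 9.00 M·s with 3.5% free electrophile, so the flask must be carried beyond the readings. In one extreme the tail stops there, and 96.5% has reacted. In the other, alpha's mean logarithmic fall per exposure, 12.7 M⁻¹ min⁻¹, simply continues, leaving 1.11% free. The mean looks too steep for the fall ahead: from 4.00 min to 10.0 min alpha's readings give a lower fall per exposure, 9.73 M⁻¹ min⁻¹. But alpha's free electrophile still reads lower at its last reading than at the one before, 3.5% against 5.7%, so I do not let the tail stop there. I take the logarithmic middle, 1.97% free, or 98.0% reacted.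

The forecast, which expects that “free electrophile keeps falling”, gives 97.5% (95.5% to 99%) and guesses pH 7 (5 to 9.5).

The flask gives 97.7% reacted and pH 6.09.

    electrophile + nucleophile → acid + product + leaving group (k = 68.0 M⁻¹ min⁻¹)
    protonated nucleophile ⇌ nucleophile + acid, settled at all times (K = 4.00 × 10⁻⁵ M)
    buffer acid ⇌ buffer base + acid, settled at all times (K = 2.50 × 10⁻⁶ M)
    electrophile + product ⇌ idle adduct, settled at all times (K = 1900 M⁻¹)

The electrophile's half-life by the first step at charged concentrations, 0.57 min, is short against 12 min, so exposure 14.4 M·s spans 21.2 such half-lives, yet the 2.3% left free is 5.44 halvings. Meanwhile the nucleophile's half-life by that step stretches from 1.4 min at 0.575 min to 22 min at 12.0 min.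

A neighbour with the same equivalents at 0.0080 M has exposure 5.76 M·s, close to gamma's final 6.00 M·s, so gamma's last reading promises about 94.8% reacted. That neighbour gives 93.7%.

The readings stem from a simulated flask from invented constants; noise was put on by code.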